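**Retrosynthetic overview**
1. Target 18 ⇐ furylmethanol 17: one enantioselective all-syn hydrogenation of the furan sets C2, C3 and C4 (all-cis) at once.
2. 17 ⇐ ester 16 ⇐ furan 12 + arene 15: ester reduction; Friedel–Crafts benzylation joins the 2,4,5-trimethoxyphenyl ring to the furan CH2.
3. 12 ⇐ cyclopropenyl ketone 11: CuI-catalysed ring expansion to the 2,3,4-trisubstituted furan (key step); 11 ⇐ diazo ketoester 9 + alkyne 10 by Rh-carbenoid cyclopropenation.
4. 9 ⇐ 3,4,5-trimethoxybenzaldehyde 6 + ethyl diazoacetate 7; 6 ⇐ p-cresol 1; 15 ⇐ 1,4-benzoquinone 13.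
5. Ring order: cyclopropene, then furan by ring expansion, then tetrahydrofuran by hydrogenation; the two benzene rings come from 1 and 13.

Assumption: the ligand enantiomer that gives the (2R,3R,4R) series in step 10 is settled by one trial run; (R,R) is written and (S,S) is used if the sense is opposite.

**Route**

Step 1
Reactants: 1 p-cresol
Product: 4 3,5-dibromo-4-hydroxybenzaldehyde, via 2,6-dibromo-4-methylphenol 2 (not isolated), via 2,6-dibromo-4-(dibromomethyl)phenol 3 (not isolated)
Conditions: Br2 (4.1 equiv), o-dichlorobenzene, 30 °C then 150–160 °C; then H2O, 100 °C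
Reagents that add atoms: bromine BrBr; water O
Why: Electrophilic aromatic bromination ortho to the phenol, then thermal side-chain bromination to the benzal bromide and its hydrolysis, is the established one-pot technical route to this aldehyde.

Step 2
Reactants: 4 3,5-dibromo-4-hydroxybenzaldehyde
Product: 6 3,4,5-trimethoxybenzaldehyde, via sodium 4-formyl-2,6-dimethoxyphenolate 5 (not isolated)
Conditions: NaOMe (4.5 equiv), CuCl (5 mol%), DMF/MeOH, 110 °C; then Me2SO4 (3 equiv), 60 °C
Reagents that add atoms: sodium methoxide [Na+].[O-]C; dimethyl sulfate COS(=O)(=O)OC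
Why: Copper-catalysed Ullmann-type methoxylation of both aryl bromides (the syringaldehyde process) leaves the phenolate, which is O-methylated in the same pot (Williamson etherification).

Step 3
Reactants: 6 3,4,5-trimethoxybenzaldehyde; 7 ethyl diazoacetate
Product: 9 ethyl 2-diazo-3-oxo-3-(3,4,5-trimethoxyphenyl)propanoate, via ethyl 2-diazo-3-hydroxy-3-(3,4,5-trimethoxyphenyl)propanoate 8 (not isolated)
Conditions: 7 (1.5 equiv), DBU (20 mol%), DMSO, rt; then IBX (1.5 equiv), rt
Reagents that add atoms: none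
Why: DBU-catalysed aldol-type addition of the diazoacetate to the aldehyde followed by IBX oxidation of the carbinol in the same DMSO solution is a known one-pot entry to α-diazo-β-ketoesters.

Step 4
Reactants: 9 ethyl 2-diazo-3-oxo-3-(3,4,5-trimethoxyphenyl)propanoate; 10 3-methoxyprop-1-yne
Product: 11 ethyl 2-(methoxymethyl)-1-(3,4,5-trimethoxybenzoyl)cycloprop-2-ene-1-carboxylate (racemic)
Conditions: Rh2(OAc)4 (2 mol%), 10 (5 equiv), CH2Cl2, 40 °C, slow addition of 9
Reagents that add atoms: none
Why: Rh-carbenoid [2+1] cyclopropenation of a terminal alkyl alkyne by an acceptor/acceptor diazo compound gives the isolable cyclopropenyl ketone at low temperature; its single stereocentre is lost in step 5.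

Step 5
Reactants: 11 ethyl 2-(methoxymethyl)-1-(3,4,5-trimethoxybenzoyl)cycloprop-2-ene-1-carboxylate
Product: 12 ethyl 4-(methoxymethyl)-2-(3,4,5-trimethoxyphenyl)furan-3-carboxylate
Conditions: CuI (5 mol%), MeCN, reflux
Reagents that add atoms: none
Why: CuI-catalysed ring-opening cycloisomerisation of cyclopropenyl ketones is a stepwise, non-pericyclic ring expansion (iodocupration, β-carbon elimination of the less substituted ring bond, O-cyclisation) that gives the 2,3,4-trisubstituted furan and not the 2,3,5-isomer.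

Step 6
Reactants: 13 1,4-benzoquinone
Product: 14 benzene-1,2,4-triyl triacetate
Conditions: Ac2O, H2SO4 (cat.), 40–50 °C
Reagents that add atoms: acetic anhydride CC(=O)OC(C)=O
Why: Thiele–Winter acetoxylation (acid-catalysed conjugate addition of acetate, enolisation and peracetylation) installs the 1,2,4-oxygen pattern in one step.

Step 7
Reactants: 14 benzene-1,2,4-triyl triacetate
Product: 15 1,2,4-trimethoxybenzene
Conditions: Me2SO4, NaOH aq, MeOH, N2, 0 °C to 60 °C
Reagents that add atoms: dimethyl sulfate COS(=O)(=O)OC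
Why: Saponification of the aryl acetates and Williamson O-methylation of the air-sensitive triol as it forms, under nitrogen, is the standard preparation of this arene.

Step 8
Reactants: 12 ethyl 4-(methoxymethyl)-2-(3,4,5-trimethoxyphenyl)furan-3-carboxylate; 15 1,2,4-trimethoxybenzene
Product: 16 ethyl 2-(3,4,5-trimethoxyphenyl)-4-[(2,4,5-trimethoxyphenyl)methyl]furan-3-carboxylate
Conditions: 15 (3 equiv), TfOH (10 mol%), HFIP, 0 °C to rt
Reagents that add atoms: none
Why: Friedel–Crafts benzylation, in which acid ionises the methyl ether to a 3-furylmethyl cation stabilised by the ring oxygen and the cation is taken up at C5 of 15 (para to one methoxy group, ortho to another), gives the 2,4,5-trimethoxybenzyl pattern.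

Step 9
Reactants: 16 ethyl 2-(3,4,5-trimethoxyphenyl)-4-[(2,4,5-trimethoxyphenyl)methyl]furan-3-carboxylate
Product: 17 {2-(3,4,5-trimethoxyphenyl)-4-[(2,4,5-trimethoxyphenyl)methyl]furan-3-yl}methanol
Conditions: LiAlH4, THF, 0 °C
Reagents that add atoms: none
Why: Hydride reduction of the ester to the primary alcohol leaves the furan and aryl ethers untouched and gives an electron-rich furan suited to step 10.

Step 10
Reactants: 17 {2-(3,4,5-trimethoxyphenyl)-4-[(2,4,5-trimethoxyphenyl)methyl]furan-3-yl}methanol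
Product: 18 [(2R,3R,4R)-2-(3,4,5-trimethoxyphenyl)-4-[(2,4,5-trimethoxyphenyl)methyl]oxolan-3-yl]methanol (all-cis; the target CNP0238280.1)
Conditions: Ru(cod)(2-methylallyl)2 (5 mol%), (R,R)-SINpEt·HBF4 [1,3-bis((R)-1-(naphthalen-1-yl)ethyl)-4,5-dihydroimidazolium tetrafluoroborate] (10 mol%), KOtBu (10 mol%), hexane, 70 °C (catalyst formation); then 17, H2 (100 bar), toluene, 40 °C
Reagents that add atoms: none
Why: Proposed new method: enantioselective complete hydrogenation of a 2,3,4-trisubstituted 2-aryl-3-(hydroxymethyl)furan with the chiral ruthenium bis(N-heterocyclic carbene) catalyst, whose closest known use is the asymmetric hydrogenation of 2,5- and 2,4-disubstituted furans and of benzofurans; the electron-rich furan binds face-on to the ruthenium hydride, the less substituted C4=C5 bond is reduced first and fixes C4 (enantio-determining), and the remaining tetrasubstituted 2-aryl enol ether C2=C3 bond takes up H2 on the same face, anti to the new C4 benzyl group, so that the aryl, CH2OH and benzyl groups end up all-cis as (2R,3R,4R) while the two trimethoxyphenyl rings stay intact at 40 °C.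

**Compound list**
1 | p-cresol (4-methylphenol) | Cc1ccc(O)cc1 | starting material
2 | 2,6-dibromo-4-methylphenol | Cc1cc(Br)c(O)c(Br)c1 | intermediate
3 | 2,6-dibromo-4-(dibromomethyl)phenol | BrC(Br)c1cc(Br)c(O)c(Br)c1 | intermediate
4 | 3,5-dibromo-4-hydroxybenzaldehyde | O=Cc1cc(Br)c(O)c(Br)c1 | intermediate
5 | sodium 4-formyl-2,6-dimethoxyphenolate | COc1cc(C=O)cc(OC)c1[O-].[Na+] | intermediate
6 | 3,4,5-trimethoxybenzaldehyde | COc1cc(C=O)cc(OC)c1OC | intermediate
7 | ethyl diazoacetate | CCOC(=O)C=[N+]=[N-] | starting material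
8 | ethyl 2-diazo-3-hydroxy-3-(3,4,5-trimethoxyphenyl)propanoate (racemic) | CCOC(=O)C(=[N+]=[N-])C(O)c1cc(OC)c(OC)c(OC)c1 | intermediate
9 | ethyl 2-diazo-3-oxo-3-(3,4,5-trimethoxyphenyl)propanoate | CCOC(=O)C(=[N+]=[N-])C(=O)c1cc(OC)c(OC)c(OC)c1 | intermediate
10 | 3-methoxyprop-1-yne (methyl propargyl ether) | COCC#C | starting material
11 | ethyl 2-(methoxymethyl)-1-(3,4,5-trimethoxybenzoyl)cycloprop-2-ene-1-carboxylate (racemic) | CCOC(=O)C1(C(=O)c2cc(OC)c(OC)c(OC)c2)C=C1COC | intermediate
12 | ethyl 4-(methoxymethyl)-2-(3,4,5-trimethoxyphenyl)furan-3-carboxylate | CCOC(=O)c1c(COC)coc1-c1cc(OC)c(OC)c(OC)c1 | intermediate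
13 | 1,4-benzoquinone | O=C1C=CC(=O)C=C1 | starting material
14 | benzene-1,2,4-triyl triacetate | CC(=O)Oc1ccc(OC(C)=O)c(OC(C)=O)c1 | intermediate
15 | 1,2,4-trimethoxybenzene | COc1ccc(OC)c(OC)c1 | intermediate
16 | ethyl 2-(3,4,5-trimethoxyphenyl)-4-[(2,4,5-trimethoxyphenyl)methyl]furan-3-carboxylate | CCOC(=O)c1c(Cc2cc(OC)c(OC)cc2OC)coc1-c1cc(OC)c(OC)c(OC)c1 | intermediate
17 | {2-(3,4,5-trimethoxyphenyl)-4-[(2,4,5-trimethoxyphenyl)methyl]furan-3-yl}methanol | OCc1c(Cc2cc(OC)c(OC)cc2OC)coc1-c1cc(OC)c(OC)c(OC)c1 | intermediate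
18 | [(2R,3R,4R)-2-(3,4,5-trimethoxyphenyl)-4-[(2,4,5-trimethoxyphenyl)methyl]oxolan-3-yl]methanol | COc1cc(OC)c(OC)cc1C[C@H]1CO[C@@H](c2cc(OC)c(OC)c(OC)c2)[C@H]1CO | target

**Count**
Total steps: 10. Longest linear sequence: 8 steps (1, 2, 3, 4, 5, 8, 9, 10); steps 6 and 7 make the second arene in a side branch.

**Three steps most likely to fail**

Step 10 (the new hydrogenation). The tetrasubstituted C2=C3 bond may be reduced slowly, or the enantioselectivity may be low. The fallback sets out from 16 and comes back at 18, using known chemistry. Heterogeneous all-syn hydrogenation of the 3-furoate over Rh/Al2O3 (H2, 50 bar, EtOAc, rt) gives the racemic all-cis ester. This is a 1:1 mixture of ethyl (2R,3S,4R)-2-(3,4,5-trimethoxyphenyl)-4-[(2,4,5-trimethoxyphenyl)methyl]oxolane-3-carboxylate F1 and its enantiomer, ethyl (2S,3R,4S)-2-(3,4,5-trimethoxyphenyl)-4-[(2,4,5-trimethoxyphenyl)methyl]oxolane-3-carboxylate F2. Reduction with LiAlH4 at −20 °C, cold to avoid epimerising the ester α-carbon, gives 18 together with its enantiomer [(2S,3S,4S)-2-(3,4,5-trimethoxyphenyl)-4-[(2,4,5-trimethoxyphenyl)methyl]oxolan-3-yl]methanol F3. Preparative chiral SFC then delivers 18.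

Step 8 (Friedel–Crafts benzylation). The furylmethyl cation may instead attack C5 of another furan, or the acid may degrade the furan. The fallback replaces the cationic coupling by a cross-coupling; it sets out from 12 and 15 and comes back at 16. HBr in AcOH at rt converts 12 into ethyl 4-(bromomethyl)-2-(3,4,5-trimethoxyphenyl)furan-3-carboxylate F4. Bromination of 15 (NBS, MeCN) gives 1-bromo-2,4,5-trimethoxybenzene F5. Bromine–lithium exchange (n-BuLi, THF, −78 °C), B(OMe)3 and aqueous acid then give (2,4,5-trimethoxyphenyl)boronic acid F6. Suzuki–Miyaura coupling of F4 with F6 (Pd(PPh3)4, K2CO3, DME/H2O, 80 °C) gives 16.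

Step 4 (cyclopropenation). The carbenoid may be diverted by the ether oxygen (oxonium ylide) or go straight to the 2,3,5-furan. The fallback brings the second arene in on an alkyne that has no propargylic oxygen; it sets out from 15 and 9 and comes back at 16, so that step 8 is not needed. Chloromethylation of 15 (paraformaldehyde, HCl, AcOH) gives 1-(chloromethyl)-2,4,5-trimethoxybenzene F7. Copper-catalysed coupling with ethynylmagnesium bromide (CuBr cat., THF) gives 1,2,4-trimethoxy-5-(prop-2-yn-1-yl)benzene F8. Cyclopropenation of F8 with 9 (Rh2(OAc)4, CH2Cl2, slow addition) gives ethyl 1-(3,4,5-trimethoxybenzoyl)-2-[(2,4,5-trimethoxyphenyl)methyl]cycloprop-2-ene-1-carboxylate F9. The same CuI ring expansion as in step 5 (CuI, MeCN, reflux) turns F9 into 16.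

**Further compounds**
F1 | step 10 | ethyl (2R,3S,4R)-2-(3,4,5-trimethoxyphenyl)-4-[(2,4,5-trimethoxyphenyl)methyl]oxolane-3-carboxylate | COc1cc(OC)c(OC)cc1C[C@H]1CO[C@@H](c2cc(OC)c(OC)c(OC)c2)[C@H]1C(=O)OCC
F2 | step 10 | ethyl (2S,3R,4S)-2-(3,4,5-trimethoxyphenyl)-4-[(2,4,5-trimethoxyphenyl)methyl]oxolane-3-carboxylate | COc1cc(OC)c(OC)cc1C[C@@H]1CO[C@H](c2cc(OC)c(OC)c(OC)c2)[C@@H]1C(=O)OCC
F3 | step 10 | [(2S,3S,4S)-2-(3,4,5-trimethoxyphenyl)-4-[(2,4,5-trimethoxyphenyl)methyl]oxolan-3-yl]methanol | COc1cc(OC)c(OC)cc1C[C@@H]1CO[C@H](c2cc(OC)c(OC)c(OC)c2)[C@@H]1CO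
F4 | step 8 | ethyl 4-(bromomethyl)-2-(3,4,5-trimethoxyphenyl)furan-3-carboxylate | CCOC(=O)c1c(CBr)coc1-c1cc(OC)c(OC)c(OC)c1
F5 | step 8 | 1-bromo-2,4,5-trimethoxybenzene | COc1cc(OC)c(Br)cc1OC
F6 | step 8 | (2,4,5-trimethoxyphenyl)boronic acid | COc1cc(OC)c(B(O)O)cc1OC
F7 | step 4 | 1-(chloromethyl)-2,4,5-trimethoxybenzene | COc1cc(OC)c(CCl)cc1OC
F8 | step 4 | 1,2,4-trimethoxy-5-(prop-2-yn-1-yl)benzene | COc1cc(OC)c(CC#C)cc1OC
F9 | step 4 | ethyl 1-(3,4,5-trimethoxybenzoyl)-2-[(2,4,5-trimethoxyphenyl)methyl]cycloprop-2-ene-1-carboxylate (racemic) | CCOC(=O)C1(C(=O)c2cc(OC)c(OC)c(OC)c2)C=C1Cc1cc(OC)c(OC)cc1OC
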